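Take the ratio of target's hourly rise to the substrate charged: it is a fractional rate, and from it you can build a ladder of times for this flask, which holds 2.0 M of substrate under 2.20 M of reagent in the second phase and is read at 10 h.

| flask | substrate | reagent in the second phase | remark | time | volume of the second phase over the first |
|---|---|---|---|---|---|
| Friday's | 1 M | 2.2 M | run made earlier |  |  |
| Monday's | 1.5 M | 2.2 M | run made earlier |  |  |
| Tuesday's | 2 M | 1.1 M | run made earlier |  |  |
| flask | 2.0 M | 2.20 M |  | 10 h | 2.0 |

| run | time / h | target / % |
|---|---|---|
| Friday's | 0.417 | 0.3 |
| Friday's | 1.33 | 4.4 |
| Friday's | 2.00 | 9.2 |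
| Friday's | 3.00 | 15.6 |
| Friday's | 5.00 | 24.6 |
| Friday's | 6.00 | 27.1 |
| Monday's | 0.417 | 1.1 |
| Monday's | 1.33 | 4.4 |
| Monday's | 2.00 | 8.6 |
| Monday's | 3.00 | 13.4 |
| Monday's | 5.00 | 23.7 |
| Monday's | 6.00 | 25.7 |
| Tuesday's | 0.500 | 0 |
| Tuesday's | 1.50 | 3.0 |
| Tuesday's | 3.00 | 8.7 |
| Tuesday's | 4.00 | 8.4 |
| Tuesday's | 6.00 | 13.2 |

(readings scatter by 1 percentage point)

- in the second phase: reagent in the second phase; everything else is in the first
- charges count per volume of the first phase; a concentration in a rate is the amount of a species over the volume of its own phase; every rate counts per litre of the first phase
- the earlier runs hold the two phases in the same ratio of volumes as the flask asked about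

1. how much target there is at 10 h, in percent of the substrate charged
2. the change that raises the amount of target at 10 h, in percent of the substrate charged most ("none" if none brings more than 2 percentage points) (theta / epsilon / none)
3. amount of target at 10 h, in percent of the substrate charged, after epsilon

- theta: doubling the amount of reagent in the second phase, all else as stated
- epsilon: doubling the transfer coefficient of the reagent in the second phase, all else as stated

The shortest rung is the lag. Friday's run shows 0.3% of target at 0.417 h, so you should expect a short delay before the rise begins.

The next rung comes from Friday's and Monday's runs, which carry the flask's reagent charge. Between 1.33 h and 3.00 h they rise, on average, by 0.0605 h⁻¹, a reading with its scatter. Treat this as a pseudo-first-order constant for substrate. It gives the substrate half-time, the time in which this rate would use half of the substrate present, 11.5 h. That is longer than the 10 h of the flask, so I reckon about 54.6% of the substrate is left at the reading.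

Tuesday's run, with 1.1 M of reagent and 2 M of substrate, rises by 0.0380 h⁻¹, less than that rate; both settings differ from those of Friday's and Monday's runs, so this is a hint, not a proof, but I look to the reagent charge for more target.

The top rung is the slowdown: Friday's run gains 6.4 percentage points in its hour to 3.00 h, but 2.5 points in its last hour.

The forecast says 31% (25% to 37%), names theta as the best change, and gives 33% (26% to 40%) after epsilon: “Faster transfer only shortens the lag, so it gains little.”

The flask gives 32.0% of target, and theta is best, gaining 11 points against 4.1 points for epsilon, which reaches 36.1%.

    reagent in the reaction phase ⇌ reagent in the second phase, rate k1*([reagent in the reaction phase] - [reagent in the second phase]/K1) per volume of the first phase (partition coefficient = 2.10, kL = 1.50 × 10⁻⁴ s⁻¹)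
    substrate + reagent in the reaction phase → target (k = 9.00 × 10⁻⁵ M⁻¹ s⁻¹)
    reagent in the reaction phase + target → over-reacted product (k = 6.30 × 10⁻⁵ M⁻¹ s⁻¹)
    reagent in the reaction phase ⇌ dormant form (K = 2.80, k = 3.00 × 10⁻⁵ s⁻¹)

The flask's target is made 7.88 times faster than it is used up at 3.60 h, and at 10.0 h still 2.76 times faster, each step taken net. The flask keeps 62% of its substrate, more than the 54.6% reckoned from the half-time. The neighbour with 1.2 M of substrate, at the same reagent charge and time, is reckoned at the same 54.6%, since a first-order half-time does not use the substrate charge, and it keeps 54%.

All runs come from a simulation for substances that don't exist, noise included.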